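## Structural features

The target is a eudesmane: a trans-fused decalin in which ring A (C1–C5, C10) and ring B (C5–C10) share the C5–C10 bond, with O3 esterified by (S)-3-methylpentanoic acid. Ring A carries four contiguous stereocentres. C3 (R) bears the axial α ester oxygen, C4 (S) is a tertiary carbinol with an equatorial α hydroxyl and an axial β methyl (C15), C5 (R) has an α hydrogen, and C10 (R) is an all-carbon quaternary centre with the axial β methyl C14. The two oxygens on C3 and C4 are cis, and C15 sits 1,3-diaxial to C14. Ring B is a pulegone-type unit: the C8 ketone is conjugated to the exocyclic tetrasubstituted C7=C11 isopropylidene, between the C6 and C9 methylenes. The fragile parts are the tertiary C4 alcohol (elimination under acid), the ester (hydrolysis), and the enone (deconjugation to the isopropenyl isomer, conjugate addition), so diol and ester are best introduced last. The real difficulty is the quaternary C10 in the correct absolute sense together with its trans relation to C5. C3 and C4 can then be relayed from the ring fusion by α-face dihydroxylation of a C3=C4 olefin. The key step uses the fact that C10 and C5 are the β and α carbons of a ring A cyclohexenone whose carbonyl is C4. One vicinal difunctionalisation therefore installs C14 on C10 and the C6–C7=C11 arm on C5, while a linear alkynyl group on C10 stands in for C9–C8.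

## Logic of the disconnections

21 ⇒ 19 + 20. The acyl–O3 bond is cut. The acid 20 is bought with its stereocentre in place, and that centre is β to the carbonyl and cannot epimerise. The forward acylation must select the secondary C3 hydroxyl over the tertiary C4 hydroxyl of 19, which the steric difference provides.

19 ⇒ 18. Both C–O bonds at C3 and C4 are cut, removing two stereocentres and leaving a trisubstituted olefin. The forward dihydroxylation must attack the α face, anti to the axial C14 methyl, and must ignore the hindered, electron-poor C7=C11 olefin.

18 ⇒ 17 ⇒ 16. No skeletal bond is cut. The C7=C11 olefin is moved out of conjugation (17) and the C8 ketone is taken back to a carbinol (16), which exposes a homoallylic alcohol, the retron of a carbonyl-ene reaction. Forward, this needs a neutral oxidation and a base isomerisation driven by conjugation.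

16 ⇒ 15. The C7–C8 bond is cut and ring B disappears, leaving a monocyclic aldehyde with a prenyl arm. The forward ring closure requires C6 and C9 to be trans on ring A, and the aldehyde must choose the prenyl olefin over the ring A olefin.

15 ⇒ 13 ⇒ 12. The C8 aldehyde is traced to a terminal alkyne and then to its silyl-capped form. The alkyne is a robust two-carbon handle that survives organometallic steps. Forward, the alkyne must be hydrated in the anti-Markovnikov sense in the presence of two trisubstituted olefins.

12 ⇒ 11 ⇒ 9 (+ 6). The C4–C15 bond is cut through the enol triflate 11, which returns the C4 ketone of 9, the activating group of the key step. Forward, enolisation must go towards C3 and away from C5, which also removes the acidity of C5–H.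

9 ⇒ 5 + 6 + 7. The C10–C14 and C5–C6 bonds are cut together. This removes both ring-fusion stereocentres and reduces the problem to an achiral enynone. Forward, a catalyst must control the absolute configuration at C10 and 1,4 versus 1,6 addition, and the substrate must control the face of alkylation at C5.

5 ⇒ 1 + 2. The C10–C9 bond is cut; an acetylide adds to a vinylogous ester and the enone is transposed on acidic work-up. Both partners are commercial.

## Other disconnections considered

Alternative 1: Ring B is cut at C5–C6 and C9–C10. The forward step is an enantioselective Diels–Alder reaction, catalysed by a chiral cationic oxazaborolidine, between the dienophile (E)-2-methyl-4-oxopent-2-enal A1 and the diene triethyl[(2-methyl-3-methylidenepent-4-en-2-yl)oxy]silane A2, giving the cyclohexene A3.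
- In favour: ring B, the quaternary C10 and C5 arise in one concerted step. The trans relation of C1 and C4 follows stereospecifically from the E geometry of A1. On this point the alternative is better than the chosen plan, whose C5 configuration depends on a kinetic enolate alkylation. The C11 oxygen already present in A3 would give the isopropylidene by β-elimination once C8 is oxidised, which is shorter than the ene, oxidation and isomerisation sequence.
- Against: A3 contains neither C2 nor C3. Ring A would have to be annulated between a neopentyl aldehyde and a methyl ketone, the two carbonyls would have to be told apart, and C3 and C4 would have to be set without the easy α-face dihydroxylation. A1 has two acceptor carbonyls that direct the unsymmetrical diene in opposite senses, so regiochemistry depends on selective activation of the formyl group. Neither A1 nor A2 is a catalogue compound.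
- Comparison: on structure the two plans are equal in fixing C5 and C10. On mechanism the cycloaddition is the more secure for relative configuration. On step economy the alternative is expected to be longer because ring A must still be built.

Alternative 2: The bonds C4–C5 and C9–C10 are cut back to an acyclic chain. Forward, a chiral cationic bisphosphine complex of monovalent gold, for example a (bisphosphine)(AuCl)2 complex activated with AgSbF6, would bicyclise the enyne tert-butyldimethyl{[(E)-6-methylundeca-1,5-dien-9-yn-2-yl]oxy}silane A4 to the trans-fused bicyclic ketone 11,12,13-trinoreudesm-3-en-8-one A5.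
- In favour: both rings, both fusion centres, the C3=C4 olefin with C15 and the C8 ketone appear in one catalytic operation. The trans fusion is tied to the E olefin through a chair–chair transition state. After the key step only an isopropylidenation at C7 separates A5 from 18, followed by steps 10 and 11. After the key step this alternative is therefore shorter than the chosen plan.
- Against: A4 must be made as a geometrically pure trisubstituted E olefin carrying a regiodefined silyl enol ether, which takes several steps and gives an acid-labile substrate. Enantioselective gold bicyclisation of a methyl-capped internal alkyne terminated by a silyl enol ether has thinner precedent than the copper chemistry of the chosen plan, and enantiocontrol by a linear two-coordinate metal far from the forming centres is harder to predict.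
- Comparison: the overall count is expected to be similar or slightly lower. The risk is concentrated in one step of weaker precedent, whereas the chosen plan spreads it over well-known reaction types.

Alternative 3: Ring A is cut at C1–C2 and C5–C10. Forward, (E)-β-ocimene A6 would add as the diene to 2-{2-[(tert-butyldimethylsilyl)oxy]ethyl}prop-2-enal A7 under a chiral cationic oxazaborolidine to give the endo adduct A8.
- In favour: A6 is a cheap terpene that brings C15, the C3=C4 olefin and the complete prenyl arm. No triflate, methyl coupling or alkyne manipulation is needed, so on ring A economy the alternative is better. The concerted cycloaddition sets C5 and C10 together, and the silyloxyethyl arm would lead to 15 and the same endgame, which makes the two plans equal from there on.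
- Against: the formyl group on C10 is the future C14 and must be reduced to methyl next to a quaternary centre, which costs two or three steps. Commercial A6 contains its Z isomer, which cannot easily reach the reactive diene conformation. 2-Substituted acroleins often show a weak or reversed endo preference, so the cis relation of formyl and prenyl is not assured. A7 has to be prepared.
- Comparison: structure and endgame are equal, the mechanism is less certain in its endo/exo outcome, and the step count is estimated as equal to slightly higher.

Key step: step 2

Remarks on the chemistry: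
- (S)-3-Methylpentanoic acid is taken as a commercial, enantiopure compound.
- L* is 1-mesityl-3-(1-hydroxy-4-methylpentan-2-yl)-4,5-dihydroimidazolium hexafluorophosphate, a leucinol-derived carbene precursor available in both antipodes. The antipode that delivers the (S) quaternary centre of 9 is selected by trial.
- The structures of the key-step precursor and product map correctly onto the target. C10 is S in 9 and R in 21 only because the CIP priorities change.
- Equilibration at C5 of 9 is not relied on. The C5 epimer can place both prenyl and methyl equatorial with the alkyne axial, so it may well be the more stable one. Compound 9 is therefore handled without base and C5 is locked in step 3.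
- Compound 16 is drawn as the expected all-equatorial C7/C8 isomer; any other C7/C8 isomer converges at 18.

## Route

Step 1
Reactants: 1 trimethylsilylacetylene; 2 3-ethoxycyclohex-2-en-1-one
Product: 5 3-[(trimethylsilyl)ethynyl]cyclohex-2-en-1-one, via lithium (trimethylsilyl)acetylide 3 (not isolated), via lithium alkoxide adduct 4 (not isolated)
Conditions: n-BuLi, THF, −78 °C; then 2, −78 → 0 °C; then 2 M aq. HCl, rt
Reagents that add atoms: water, O
Why: Stork–Danheiser alkylative enone transposition: the acetylide adds 1,2 to the vinylogous ester and aqueous acid hydrolyses the enol ether with loss of the tertiary hydroxyl to give the 3-alkynyl enone. The C-silyl cap survives dilute acid and no stereocentre is formed.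

Step 2
Reactants: 5 3-[(trimethylsilyl)ethynyl]cyclohex-2-en-1-one; 6 methylmagnesium bromide; 7 prenyl bromide
Product: 9 (2R,3S)-3-methyl-2-(3-methylbut-2-en-1-yl)-3-[(trimethylsilyl)ethynyl]cyclohexan-1-one, via bromomagnesium enolate 8 (not isolated)
Conditions: Cu(OTf)2 (3 mol %), L* (4 mol %), 6 (1.2 equiv), Et2O, −30 → 0 °C, slow addition of 5; then DMPU, 7 (3 equiv), 0 °C → rt; sat. aq. NH4Cl, 0 °C
Reagents that add atoms: none
Why: The Grignard reagent deprotonates the imidazolinium salt and generates a chiral carbene–methylcopper species that complexes the enone, transfers methyl to C10 and releases the bromomagnesium enolate 8, which then displaces bromide from 7 at C5. The closest known reaction type is the copper–carbene-catalysed enantioselective 1,4-addition of Grignard reagents to 3-substituted cyclohexenones, 3-alkynyl enones included, with trapping of the magnesium enolate by an allylic halide. No ring is closed. C10 is set by the chiral carbene on copper (catalyst control), the ligand antipode being chosen so that methyl enters on the face that gives the S centre. C5 is set by the substrate: in the half-chair enolate the slim alkynyl group takes the pseudoaxial site on C10 and the bromide is attacked along the chair-like axial trajectory anti to it, so C6 ends up trans to the alkyne and cis to the methyl. The step needs 1,4 over 1,6 and 1,2 addition, which the ligand-accelerated copper pathway and slow addition of 5 secure, and C- over O-alkylation and SN2 over SN2', which the soft primary allylic bromide favours. It also needs mono-alkylation, for which DMPU, excess 7 and low temperature are used, and a cold neutral quench so that C5 is not equilibrated.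

Step 3
Reactants: 9 (2R,3S)-3-methyl-2-(3-methylbut-2-en-1-yl)-3-[(trimethylsilyl)ethynyl]cyclohexan-1-one
Product: 11 (5S,6R)-5-methyl-6-(3-methylbut-2-en-1-yl)-5-[(trimethylsilyl)ethynyl]cyclohex-1-en-1-yl trifluoromethanesulfonate, via kinetic lithium enolate 10 (not isolated)
Conditions: LDA (LiN(i-Pr)2, 1.1 equiv), THF, −78 °C; PhNTf2, −78 → 0 °C; sat. aq. NH4Cl
Reagents that add atoms: N-phenylbis(trifluoromethanesulfonimide), O=S(=O)(N(c1ccccc1)S(=O)(=O)C(F)(F)F)C(F)(F)F
Why: Kinetic deprotonation by the hindered amide takes the open C3 methylene and not the tertiary C5–H next to the quaternary centre, and O-sulfonylation gives the enol triflate. C5 is untouched and afterwards is no longer α to a carbonyl, so its configuration is fixed.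

Step 4
Reactants: 11 (5S,6R)-5-methyl-6-(3-methylbut-2-en-1-yl)-5-[(trimethylsilyl)ethynyl]cyclohex-1-en-1-yl trifluoromethanesulfonate; 6 methylmagnesium bromide
Product: 12 trimethyl{[(1S,2S)-1,3-dimethyl-2-(3-methylbut-2-en-1-yl)cyclohex-3-en-1-yl]ethynyl}silane
Conditions: Fe(acac)3 (10 mol %), 6 (1.5 equiv), THF/NMP, −30 → 0 °C
Reagents that add atoms: none
Why: Iron-catalysed Kumada-type cross-coupling of an alkenyl triflate with an alkyl Grignard reagent, fast at low temperature and tolerant of silylalkynes and isolated olefins. The position of the C3=C4 olefin is defined by the triflate.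

Step 5
Reactants: 12 trimethyl{[(1S,2S)-1,3-dimethyl-2-(3-methylbut-2-en-1-yl)cyclohex-3-en-1-yl]ethynyl}silane
Product: 13 (5S,6S)-5-ethynyl-1,5-dimethyl-6-(3-methylbut-2-en-1-yl)cyclohex-1-ene
Conditions: K2CO3 (0.2 equiv), MeOH, rt
Reagents that add atoms: none
Why: Methanolysis of the C(sp)–Si bond by catalytic methoxide (protodesilylation of an alkynylsilane); the olefins and both stereocentres are inert.

Step 6
Reactants: 13 (5S,6S)-5-ethynyl-1,5-dimethyl-6-(3-methylbut-2-en-1-yl)cyclohex-1-ene
Product: 15 2-[(1R,2R)-1,3-dimethyl-2-(3-methylbut-2-en-1-yl)cyclohex-3-en-1-yl]acetaldehyde, via (E)-alkenyldicyclohexylborane 14 (not isolated)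
Conditions: Cy2BH (1.1 equiv), THF, 0 °C → rt; then 30% H2O2, aq. NaHCO3, 0 °C → rt
Reagents that add atoms: hydrogen peroxide, OO
Why: Brown hydroboration–oxidation: the bulky dialkylborane adds once, syn and with boron on the terminal carbon, to the alkyne far faster than to trisubstituted olefins, and oxidation of the alkenylborane gives the enol and hence the C8 aldehyde. The bicarbonate buffer keeps the aldehyde from aldol reactions.

Step 7
Reactants: 15 2-[(1R,2R)-1,3-dimethyl-2-(3-methylbut-2-en-1-yl)cyclohex-3-en-1-yl]acetaldehyde
Product: 16 (5R,7R,8S,10R)-eudesma-3,11-dien-8-ol (trans-fused; 8α-hydroxyl and 7β-isopropenyl, both equatorial)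
Conditions: ZnBr2 (1.0 equiv), CH2Cl2, 0 °C → rt
Reagents that add atoms: none
Why: Lewis-acid-promoted intramolecular carbonyl-ene reaction of the citronellal-to-isopulegol type: C7 of the prenyl group attacks the zinc-bound aldehyde through a six-membered chair with hydrogen transfer from a C11 methyl, forming C7–C8 and ring B. The trans fusion is preset by C5 and C10, and the new C7 and C8 centres, expected equatorial, are both erased later.

Step 8
Reactants: 16 (5R,7R,8S,10R)-eudesma-3,11-dien-8-ol
Product: 17 (5R,7R,10R)-eudesma-3,11-dien-8-one
Conditions: Dess–Martin periodinane, NaHCO3, CH2Cl2, 0 °C → rt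
Reagents that add atoms: none
Why: Dess–Martin oxidation of a secondary alcohol under buffered, near-neutral conditions; both olefins are left alone.

Step 9
Reactants: 17 (5R,7R,10R)-eudesma-3,11-dien-8-one
Product: 18 (5R,10R)-eudesma-3,7(11)-dien-8-one
Conditions: DBU (0.5 equiv), CH2Cl2, rt
Reagents that add atoms: none
Why: Base-mediated conjugation of a β,γ-unsaturated ketone through its dienolate (isopulegone-to-pulegone type), driven by conjugation and the tetrasubstituted olefin. C5 and C10 carry no acidic hydrogen and are unaffected.

Step 10
Reactants: 18 (5R,10R)-eudesma-3,7(11)-dien-8-one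
Product: 19 (3R,4S,5R,10R)-3,4-dihydroxyeudesm-7(11)-en-8-one (3α,4α-diol)
Conditions: OsO4 (2 mol %), NMO (1.5 equiv), acetone/H2O (4:1 v/v), 0 °C → rt; aq. Na2SO3
Reagents that add atoms: osmium tetroxide (catalytic oxygen carrier), O=[Os](=O)(=O)=O; N-methylmorpholine N-oxide, C[N+]1([O-])CCOCC1; water, O
Why: Upjohn dihydroxylation: the electron-rich trisubstituted C3=C4 olefin reacts in preference to the hindered, electron-poor tetrasubstituted enone olefin. Osmium adds suprafacially on the α face, anti to the axial C14 methyl, which sets C3 (R) and C4 (S) with the two oxygens cis.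

Step 11
Reactants: 19 (3R,4S,5R,10R)-3,4-dihydroxyeudesm-7(11)-en-8-one; 20 (S)-3-methylpentanoic acid
Product: 21 (3R,4S,5R,10R)-4-hydroxy-8-oxoeudesm-7(11)-en-3-yl (3S)-3-methylpentanoate
Conditions: DCC (1.5 equiv), DMAP (0.3 equiv), CH2Cl2, 0 °C → rt
Reagents that add atoms: none
Why: Steglich esterification: only the secondary C3 hydroxyl is acylated, the tertiary C4 hydroxyl being too hindered. The stereocentre of the acid is β to the carbonyl and cannot epimerise.

## Compound list

1 | trimethylsilylacetylene | C#C[Si](C)(C)C | starting material
2 | 3-ethoxycyclohex-2-en-1-one | CCOC1=CC(=O)CCC1 | starting material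
3 | lithium (trimethylsilyl)acetylide | [Li]C#C[Si](C)(C)C | intermediate
4 | lithium 3-ethoxy-1-[(trimethylsilyl)ethynyl]cyclohex-2-en-1-olate (racemic) | [Li]OC1(C#C[Si](C)(C)C)C=C(OCC)CCC1 | intermediate
5 | 3-[(trimethylsilyl)ethynyl]cyclohex-2-en-1-one | O=C1C=C(C#C[Si](C)(C)C)CCC1 | intermediate
6 | methylmagnesium bromide | C[Mg]Br | starting material
7 | prenyl bromide (1-bromo-3-methylbut-2-ene) | CC(C)=CCBr | starting material
8 | bromomagnesium (S)-3-methyl-3-[(trimethylsilyl)ethynyl]cyclohex-1-en-1-olate | Br[Mg]OC1=C[C@@](C)(C#C[Si](C)(C)C)CCC1 | intermediate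
9 | (2R,3S)-3-methyl-2-(3-methylbut-2-en-1-yl)-3-[(trimethylsilyl)ethynyl]cyclohexan-1-one (prenyl cis to methyl, trans to alkynyl) | O=C1CCC[C@](C)(C#C[Si](C)(C)C)[C@H]1CC=C(C)C | intermediate
10 | lithium (5S,6R)-5-methyl-6-(3-methylbut-2-en-1-yl)-5-[(trimethylsilyl)ethynyl]cyclohex-1-en-1-olate | [Li]OC1=CCC[C@](C)(C#C[Si](C)(C)C)[C@H]1CC=C(C)C | intermediate
11 | (5S,6R)-5-methyl-6-(3-methylbut-2-en-1-yl)-5-[(trimethylsilyl)ethynyl]cyclohex-1-en-1-yl trifluoromethanesulfonate | O=S(=O)(OC1=CCC[C@](C)(C#C[Si](C)(C)C)[C@H]1CC=C(C)C)C(F)(F)F | intermediate
12 | trimethyl{[(1S,2S)-1,3-dimethyl-2-(3-methylbut-2-en-1-yl)cyclohex-3-en-1-yl]ethynyl}silane | CC1=CCC[C@](C)(C#C[Si](C)(C)C)[C@H]1CC=C(C)C | intermediate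
13 | (5S,6S)-5-ethynyl-1,5-dimethyl-6-(3-methylbut-2-en-1-yl)cyclohex-1-ene | CC1=CCC[C@](C)(C#C)[C@H]1CC=C(C)C | intermediate
14 | dicyclohexyl{(E)-2-[(1R,2S)-1,3-dimethyl-2-(3-methylbut-2-en-1-yl)cyclohex-3-en-1-yl]ethenyl}borane | CC1=CCC[C@](C)(/C=C/B(C2CCCCC2)C2CCCCC2)[C@H]1CC=C(C)C | intermediate
15 | 2-[(1R,2R)-1,3-dimethyl-2-(3-methylbut-2-en-1-yl)cyclohex-3-en-1-yl]acetaldehyde | CC1=CCC[C@](C)(CC=O)[C@H]1CC=C(C)C | intermediate
16 | (5R,7R,8S,10R)-eudesma-3,11-dien-8-ol | CC1=CCC[C@]2(C)C[C@H](O)[C@@H](C(C)=C)C[C@@H]12 | intermediate
17 | (5R,7R,10R)-eudesma-3,11-dien-8-one | CC1=CCC[C@]2(C)CC(=O)[C@@H](C(C)=C)C[C@@H]12 | intermediate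
18 | (5R,10R)-eudesma-3,7(11)-dien-8-one | CC1=CCC[C@]2(C)CC(=O)C(=C(C)C)C[C@@H]12 | intermediate
19 | (3R,4S,5R,10R)-3,4-dihydroxyeudesm-7(11)-en-8-one | O[C@@H]1CC[C@]2(C)CC(=O)C(=C(C)C)C[C@H]2[C@]1(C)O | intermediate
20 | (S)-3-methylpentanoic acid | CC[C@H](C)CC(=O)O | starting material
21 | (3R,4S,5R,10R)-4-hydroxy-8-oxoeudesm-7(11)-en-3-yl (3S)-3-methylpentanoate | CC[C@H](C)CC(=O)O[C@@H]1CC[C@]2(C)CC(=O)C(=C(C)C)C[C@H]2[C@]1(C)O | target

## Step count and least certain steps

Total step count: 11. Longest linear sequence: 11 steps (from 1 and 2 to 21); 6, 7 and 20 are purchased.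

**Step 2 (key step).** Three things are most likely to go wrong.
- C-alkylation of the hindered magnesium enolate next to the new quaternary centre may be slow. Proton transfer between enolate and product could then compete, leading to alkylation at C3 and to double alkylation.
- Facial selectivity at C5 rests only on the modest preference of the alkynyl group for the axial site, so it may be poor.
- With the small methyl nucleophile, enantioselectivity or 1,4 versus 1,6 selectivity may be eroded.

The fallback separates the two bond formations. It sets out from 5: the copper-catalysed addition of 6 is run alone and the enolate 8 is quenched with Me3SiCl and Et3N to give the silyl enol ether trimethyl{[(S)-3-methyl-3-[(trimethylsilyl)ethynyl]cyclohex-1-en-1-yl]oxy}silane F1, which can be purified and assayed for enantiomeric purity. Halide-free MeLi in THF at −20 °C cleaves the O–Si bond, which is expected to be faster than attack on the alkynylsilane, to give lithium (S)-3-methyl-3-[(trimethylsilyl)ethynyl]cyclohex-1-en-1-olate F2. This more reactive, copper-free enolate is alkylated with 7 in THF/DMPU at −78 → −20 °C, and the sequence returns to the route at 9.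

**Step 7.** The Lewis-acid-bound aldehyde may be captured in a Prins-type process by the C3=C4 olefin of ring A instead of the prenyl group, or the product may ionise, because the reactive conformer needs the C5 arm pseudoequatorial against allylic strain from C15. The fallback changes the order so that the ring A olefin is an electron-poor enol triflate during the closure. It sets out from 11.
- K2CO3 in MeOH at 0 °C removes the silyl cap to give (5S,6R)-5-ethynyl-5-methyl-6-(3-methylbut-2-en-1-yl)cyclohex-1-en-1-yl trifluoromethanesulfonate F3.
- Cy2BH gives the alkenylborane (5R,6R)-5-[(E)-2-(dicyclohexylboranyl)ethenyl]-5-methyl-6-(3-methylbut-2-en-1-yl)cyclohex-1-en-1-yl trifluoromethanesulfonate F4, which buffered H2O2 oxidises to the aldehyde (5R,6R)-5-methyl-6-(3-methylbut-2-en-1-yl)-5-(2-oxoethyl)cyclohex-1-en-1-yl trifluoromethanesulfonate F5.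
- ZnBr2 closes ring B to (5R,7R,8S,10R)-8-hydroxy-15-noreudesma-3,11-dien-4-yl trifluoromethanesulfonate F6.
- Excess 6 with Fe(acac)3, the first equivalent being consumed by the hydroxyl, installs C15 and returns to the route at 16.

**Step 4.** The Grignard reagent may attack sulfur of the hindered triflate, which would regenerate the enolate and lead to addition at C4, or the coupling may be slow. The fallback replaces the cross-coupling by a Shapiro reaction and sets out from 9. Condensation with 2,4,6-triisopropylbenzenesulfonyl hydrazide under neutral conditions, to avoid exchange at C5, gives N'-[(2R,3S)-3-methyl-2-(3-methylbut-2-en-1-yl)-3-[(trimethylsilyl)ethynyl]cyclohexylidene]-2,4,6-triisopropylbenzenesulfonohydrazide F7. Two equivalents of n-BuLi in THF/TMEDA at −78 → 0 °C deprotonate on the C3 side and expel sulfinate and N2 to give {(5S,6S)-5-methyl-6-(3-methylbut-2-en-1-yl)-5-[(trimethylsilyl)ethynyl]cyclohex-1-en-1-yl}lithium F8. Methyl iodide then gives 12, where the route is rejoined.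

**Step 6.** Over-hydroboration, of the alkyne twice or of a trisubstituted olefin, or loss of the unhindered aldehyde during the oxidative work-up may occur. The fallback avoids boron altogether: a ruthenium-vinylidene anti-Markovnikov hydration of 13 with CpRu(MeCN)3PF6 and 5,5'-bis(trifluoromethyl)-2,2'-bipyridine in aqueous NMP, which ignores olefins, gives 15 directly. This fallback makes no new compound.

## Further compounds

F1 | step 2 | trimethyl{[(S)-3-methyl-3-[(trimethylsilyl)ethynyl]cyclohex-1-en-1-yl]oxy}silane | C[Si](C)(C)OC1=C[C@@](C)(C#C[Si](C)(C)C)CCC1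
F2 | step 2 | lithium (S)-3-methyl-3-[(trimethylsilyl)ethynyl]cyclohex-1-en-1-olate | [Li]OC1=C[C@@](C)(C#C[Si](C)(C)C)CCC1
F3 | step 7 | (5S,6R)-5-ethynyl-5-methyl-6-(3-methylbut-2-en-1-yl)cyclohex-1-en-1-yl trifluoromethanesulfonate | O=S(=O)(OC1=CCC[C@](C)(C#C)[C@H]1CC=C(C)C)C(F)(F)F
F4 | step 7 | (5R,6R)-5-[(E)-2-(dicyclohexylboranyl)ethenyl]-5-methyl-6-(3-methylbut-2-en-1-yl)cyclohex-1-en-1-yl trifluoromethanesulfonate | O=S(=O)(OC1=CCC[C@](C)(/C=C/B(C2CCCCC2)C2CCCCC2)[C@H]1CC=C(C)C)C(F)(F)F
F5 | step 7 | (5R,6R)-5-methyl-6-(3-methylbut-2-en-1-yl)-5-(2-oxoethyl)cyclohex-1-en-1-yl trifluoromethanesulfonate | O=S(=O)(OC1=CCC[C@](C)(CC=O)[C@H]1CC=C(C)C)C(F)(F)F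
F6 | step 7 | (5R,7R,8S,10R)-8-hydroxy-15-noreudesma-3,11-dien-4-yl trifluoromethanesulfonate | O=S(=O)(OC1=CCC[C@]2(C)C[C@H](O)[C@@H](C(C)=C)C[C@@H]12)C(F)(F)F
F7 | step 4 | N'-[(2R,3S)-3-methyl-2-(3-methylbut-2-en-1-yl)-3-[(trimethylsilyl)ethynyl]cyclohexylidene]-2,4,6-triisopropylbenzenesulfonohydrazide | CC(C)c1cc(C(C)C)c(c(C(C)C)c1)S(=O)(=O)NN=C1CCC[C@](C)(C#C[Si](C)(C)C)[C@H]1CC=C(C)C
F8 | step 4 | {(5S,6S)-5-methyl-6-(3-methylbut-2-en-1-yl)-5-[(trimethylsilyl)ethynyl]cyclohex-1-en-1-yl}lithium | [Li]C1=CCC[C@](C)(C#C[Si](C)(C)C)[C@H]1CC=C(C)C
F0 | step 6 | none | none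
A1 | alternative 1 | (E)-2-methyl-4-oxopent-2-enal | O=C/C(C)=C/C(C)=O
A2 | alternative 1 | triethyl[(2-methyl-3-methylidenepent-4-en-2-yl)oxy]silane | C=CC(=C)C(C)(C)O[Si](CC)(CC)CC
A3 | alternative 1 | 6-acetyl-1-methyl-4-[2-(triethylsilyloxy)propan-2-yl]cyclohex-3-ene-1-carbaldehyde (formyl and acetyl trans) | O=C[C@]1(C)CC=C(C(C)(C)O[Si](CC)(CC)CC)C[C@H]1C(C)=O
A4 | alternative 2 | tert-butyldimethyl{[(E)-6-methylundeca-1,5-dien-9-yn-2-yl]oxy}silane | C=C(O[Si](C)(C)C(C)(C)C)CC/C=C(\C)CCC#CC
A5 | alternative 2 | 11,12,13-trinoreudesm-3-en-8-one (trans-fused) | CC1=CCC[C@]2(C)CC(=O)CC[C@@H]12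
A6 | alternative 3 | (E)-β-ocimene | C=C/C(C)=C/CC=C(C)C
A7 | alternative 3 | 2-{2-[(tert-butyldimethylsilyl)oxy]ethyl}prop-2-enal | C=C(C=O)CCO[Si](C)(C)C(C)(C)C
A8 | alternative 3 | 1-{2-[(tert-butyldimethylsilyl)oxy]ethyl}-3-methyl-2-(3-methylbut-2-en-1-yl)cyclohex-3-ene-1-carbaldehyde (formyl cis to prenyl) | CC1=CCC[C@](C=O)(CCO[Si](C)(C)C(C)(C)C)[C@H]1CC=C(C)C
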